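**Plan**
1. Numbering: ring C1 (OMe), C2 (=CH), C3 (carries C7H2OBz), C4 (OH), C5 (OBz), C6 (OH). "Upper face" means the face of O5.
2. Enabling feature: O1 and O4 lie on the same (upper) face at the two allylic ends of C2=C3. This cis-1,4-dioxygenated 2-ene is what remains when the O–O bond of a cyclohexa-1,3-diene endoperoxide is reduced.
3. Retrosynthesis: remove the O5 benzoate and the O1 methyl group, and rejoin O1 and O4 to a 2,3-dioxabicyclo[2.2.2]oct-5-ene. Then cut C1–O and C4–O back to O2 and the C1=C2–C3=C4 diene, which derives from a shikimate C1 bromide by 1,4-loss of HBr.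
4. Forward: the carbocycle and C7 come intact from (−)-shikimic acid, whose C3, C2, C1, C6, C5, C4 and carboxyl carbon become C1 to C7. The only ring closed is the temporary 1,2-dioxine ring, and it is opened one step later.
5. Stereochemistry: C5 and C6 are C5 and C4 of shikimic acid. C1 and C4 are set together by the face of the cycloaddition, which is steered by the free O5–H and the bulky O6 silyl ether.
6. Two reinforcements: the C1 leaving group is an inverted bromide, so only 1,4-elimination is geometrically open. C7 is reduced to CH2OBz before the cycloaddition, so the diene is electron-rich.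

Key step: step 8

Remark: the explanations use target numbering, while the systematic names carry their own locants. Any adduct of the acyl bromide with O5–H in step 2 is assumed to be cleaved in the methanolysis half of that step.

Step 1
Reactants: 1 (−)-shikimic acid
Product: 2 methyl shikimate, methyl (3R,4S,5R)-3,4,5-trihydroxycyclohex-1-ene-1-carboxylate
Conditions: MeOH, TsOH·H2O (cat.), reflux
Reagents that add atoms: methanol, CO
Why: Fischer esterification touches only the carboxyl group, so the three carbinol centres are carried over unchanged.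

Step 2
Reactants: 2 methyl shikimate
Product: 4 methyl (3S,4S,5R)-3-bromo-4,5-dihydroxycyclohex-1-ene-1-carboxylate, via O6-acetyl bromohydrin 3 (not isolated)
Conditions: AcOCMe2COBr, MeCN, 0 °C → rt; concentrate; TsOH·H2O (cat.), MeOH, rt → 40 °C
Reagents that add atoms: 2-acetoxyisobutyryl bromide, CC(=O)OC(C)(C)C(=O)Br
Why: In the Mattocks–Moffatt reaction the cis C1/C6 diol becomes an acetoxonium ion that bromide opens by SN2 at the allylic C1 (inversion, Br on the upper face, C5 and C6 untouched), and acid-catalysed transesterification then removes the O6 acetate without forming an alkoxide that could close an epoxide.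

Step 3
Reactants: 4 bromodiol
Product: 5 methyl (3S,4S,5R)-3-bromo-4-hydroxy-5-(pivaloyloxy)cyclohex-1-ene-1-carboxylate
Conditions: PivCl (1.1 equiv), pyridine, CH2Cl2, 0 °C
Reagents that add atoms: pivaloyl chloride, CC(C)(C)C(=O)Cl
Why: This is a sterically governed selective esterification, because O5–H has a CH2 neighbour whereas O6–H is flanked by C1–Br and C5–O and is inductively deactivated, so the bulky acid chloride should acylate O5 only, and the weak base should not close the bromohydrin.

Step 4
Reactants: 5 O5-pivaloyl bromohydrin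
Product: 6 methyl (3S,4S,5R)-3-bromo-4-(tert-butyldimethylsilyloxy)-5-(pivaloyloxy)cyclohex-1-ene-1-carboxylate
Conditions: TBSOTf, 2,6-lutidine, CH2Cl2, 0 °C
Reagents that add atoms: tert-butyldimethylsilyl triflate, CC(C)(C)[Si](C)(C)OS(=O)(=O)C(F)(F)F
Why: Silyl triflate silylation reaches the hindered O6–H, and the non-nucleophilic pyridine base neither displaces the allylic bromide nor moves the pivalate.

Step 5
Reactants: 6 silylated bromide
Product: 7 methyl (3R,4R)-4-(tert-butyldimethylsilyloxy)-3-(pivaloyloxy)cyclohexa-1,5-diene-1-carboxylate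
Conditions: DBU, THF, 0 °C → rt
Reagents that add atoms: none
Why: This is an amidine-induced 1,4-dehydrobromination (vinylogous E2) in which H6 is cis to the C1 bromide, so anti 1,2-elimination to a silyl dienol ether is closed and only H4 can be lost through the C2=C3 π bond, while silyloxide at C6 is too poor a leaving group for onward aromatisation.

Step 6
Reactants: 7 diene ester
Product: 8 (1R,6R)-6-(tert-butyldimethylsilyloxy)-3-(hydroxymethyl)cyclohexa-2,4-dien-1-ol
Conditions: i-Bu2AlH (excess), CH2Cl2, −78 °C; aq. potassium sodium tartrate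
Reagents that add atoms: none
Why: DIBAL-H reduces the conjugated ester 1,2 to the C7 alcohol and cleaves the pivalate in the same operation without base, the silyl ether is inert, and the neutral work-up avoids acid-induced aromatisation.

Step 7
Reactants: 8 diene diol; 9 benzoyl chloride
Product: 10 [(3R,4R)-4-(tert-butyldimethylsilyloxy)-3-hydroxycyclohexa-1,5-dien-1-yl]methyl benzoate
Conditions: BzCl (1.05 equiv), pyridine, CH2Cl2, −40 °C
Reagents that add atoms: benzoyl chloride, O=C(Cl)c1ccccc1
Why: In this selective esterification the primary allylic C7–OH should acylate far faster than the secondary O5–H next to the silyl ether, so the C7 benzoate is installed and the directing hydroxyl stays free.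

Step 8
Reactants: 10 diene benzoate
Product: 11 [(1S,4R,7S,8R)-7-(tert-butyldimethylsilyloxy)-8-hydroxy-2,3-dioxabicyclo[2.2.2]oct-5-en-5-yl]methyl benzoate (peroxide bridge C1–O–O–C4 on the upper face)
Conditions: O2, 5,10,15,20-tetraphenylporphyrin (cat.), visible light, CH2Cl2, −30 °C
Reagents that add atoms: dioxygen, O=O
Why: The porphyrin sensitiser converts ground-state O2 into singlet oxygen, which adds suprafacially and in concert as the 2π partner across C1 and C4 of the ring-locked s-cis diene, so both C–O bonds form on one face and C2=C3 appears between them. The closest known reaction type is the [4+2] photooxygenation of cyclohexa-1,3-dienes, including 5,6-dioxygenated ones that bear an acyloxymethyl group on the diene. The one ring closed is the six-membered 3,6-dihydro-1,2-dioxine (O–C1–C2=C3–C4–O), formed by intermolecular cycloaddition and giving, together with the carbocycle, the 2,3-dioxabicyclo[2.2.2]oct-5-ene. C1 and C4 are both set by the face of approach, which the shikimate-derived centres control: the free O5–H on the upper face hydrogen-bonds the incoming oxygen in the non-polar solvent, and the O6 silyl ether covers the lower face next to C1. The step needs facial selectivity, supplied by this matched pair, and [4+2] rather than Schenck ene reactivity, supplied by the s-cis ring geometry. Keeping C7 as CH2OBz rather than as an ester leaves the diene electron-rich enough for the electrophilic oxygen.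

Step 9
Reactants: 11 endoperoxide
Product: 12 [(3S,4R,5R,6R)-4-(tert-butyldimethylsilyloxy)-3,5,6-trihydroxycyclohex-1-en-1-yl]methyl benzoate
Conditions: thiourea, MeOH/CH2Cl2, 0 °C → rt
Reagents that add atoms: none
Why: Thiourea reduction cleaves only the O–O bond, so both C–O bonds (and with them C1 and C4), the alkene, the benzoate and the silyl ether survive, and the cis-1,4-diol is released before a Kornblum–DeLaMare isomerisation can intervene.

Step 10
Reactants: 12 triol
Product: 13 C4,C5-O-isopropylidene derivative of 12 (free C1–OH; stereocentres as in 12)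
Conditions: Me2C(OMe)2, PPTS (cat.), CH2Cl2, rt
Reagents that add atoms: 2,2-dimethoxypropane, COC(C)(C)OC
Why: In this acid-catalysed transketalisation only O4 and O5 are cis-vicinal, so the dioxolane can form only there and O1–H is left as the single free hydroxyl.

Step 11
Reactants: 13 acetonide alcohol
Product: 14 C1 methyl ether of 13
Conditions: MeOTf, 2,6-di-tert-butyl-4-methylpyridine, CH2Cl2, rt → 40 °C
Reagents that add atoms: methyl triflate, COS(=O)(=O)C(F)(F)F
Why: O-alkylation with methyl triflate and a hindered pyridine proceeds without an alkoxide, so silyl migration from O6 and benzoate transfer are avoided and C1 keeps its configuration.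

Step 12
Reactants: 14 methyl ether
Product: 15 [(3S,4S,5R,6R)-4,5,6-trihydroxy-3-methoxycyclohex-1-en-1-yl]methyl benzoate
Conditions: TFA/H2O (9:1), CH2Cl2, 0 °C → rt
Reagents that add atoms: none
Why: Aqueous acid hydrolysis removes the ketal and the silyl ether in one operation, while the benzoate and the allylic methyl ether persist because the flanking C–O bonds disfavour allyl cation formation.

Step 13
Reactants: 15 triol monobenzoate; 9 benzoyl chloride
Product: 16 [(3S,4R,5R,6R)-5-(benzoyloxy)-4,6-dihydroxy-3-methoxycyclohex-1-en-1-yl]methyl benzoate (target)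
Conditions: BzCl (1.1 equiv), Ph2BOCH2CH2NH2 (10 mol %), i-Pr2NEt, MeCN, rt
Reagents that add atoms: benzoyl chloride, O=C(Cl)c1ccccc1
Why: In this borinic-acid-catalysed regioselective acylation the catalyst binds the only cis-vicinal pair O4/O5 as a tetracoordinate borinate and passes the acyl group to the equatorial O5, the same pattern as O3-selective acylation of galactopyranosides, while the pseudoaxial O4 beside the C3 branch and the unbound O6 stay free.

**Compound list**
1 | (−)-shikimic acid, (3R,4S,5R)-3,4,5-trihydroxycyclohex-1-ene-1-carboxylic acid | O[C@@H]1C=C(C(=O)O)C[C@@H](O)[C@@H]1O | starting material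
2 | methyl shikimate | O[C@@H]1C=C(C(=O)OC)C[C@@H](O)[C@@H]1O | intermediate
3 | methyl (3S,4S,5R)-4-acetoxy-3-bromo-5-hydroxycyclohex-1-ene-1-carboxylate (C1–Br up, O6–Ac down, O5–H up) | Br[C@H]1C=C(C(=O)OC)C[C@@H](O)[C@@H]1OC(C)=O | intermediate
4 | methyl (3S,4S,5R)-3-bromo-4,5-dihydroxycyclohex-1-ene-1-carboxylate | Br[C@H]1C=C(C(=O)OC)C[C@@H](O)[C@@H]1O | intermediate
5 | methyl (3S,4S,5R)-3-bromo-4-hydroxy-5-(pivaloyloxy)cyclohex-1-ene-1-carboxylate | Br[C@H]1C=C(C(=O)OC)C[C@@H](OC(=O)C(C)(C)C)[C@@H]1O | intermediate
6 | methyl (3S,4S,5R)-3-bromo-4-(tert-butyldimethylsilyloxy)-5-(pivaloyloxy)cyclohex-1-ene-1-carboxylate | Br[C@H]1C=C(C(=O)OC)C[C@@H](OC(=O)C(C)(C)C)[C@@H]1O[Si](C)(C)C(C)(C)C | intermediate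
7 | methyl (3R,4R)-4-(tert-butyldimethylsilyloxy)-3-(pivaloyloxy)cyclohexa-1,5-diene-1-carboxylate | C1=CC(C(=O)OC)=C[C@@H](OC(=O)C(C)(C)C)[C@@H]1O[Si](C)(C)C(C)(C)C | intermediate
8 | (1R,6R)-6-(tert-butyldimethylsilyloxy)-3-(hydroxymethyl)cyclohexa-2,4-dien-1-ol | C1=CC(CO)=C[C@@H](O)[C@@H]1O[Si](C)(C)C(C)(C)C | intermediate
9 | benzoyl chloride | O=C(Cl)c1ccccc1 | starting material
10 | [(3R,4R)-4-(tert-butyldimethylsilyloxy)-3-hydroxycyclohexa-1,5-dien-1-yl]methyl benzoate | C1=CC(COC(=O)c2ccccc2)=C[C@@H](O)[C@@H]1O[Si](C)(C)C(C)(C)C | intermediate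
11 | [(1S,4R,7S,8R)-7-(tert-butyldimethylsilyloxy)-8-hydroxy-2,3-dioxabicyclo[2.2.2]oct-5-en-5-yl]methyl benzoate | O1O[C@H]2C=C(COC(=O)c3ccccc3)[C@@H]1[C@@H](O)[C@@H]2O[Si](C)(C)C(C)(C)C | intermediate
12 | [(3S,4R,5R,6R)-4-(tert-butyldimethylsilyloxy)-3,5,6-trihydroxycyclohex-1-en-1-yl]methyl benzoate | O[C@H]1C=C(COC(=O)c2ccccc2)[C@@H](O)[C@@H](O)[C@@H]1O[Si](C)(C)C(C)(C)C | intermediate
13 | C4,C5-acetonide of 12 with free C1–OH | O[C@H]1C=C(COC(=O)c3ccccc3)[C@H]2OC(C)(C)O[C@H]2[C@@H]1O[Si](C)(C)C(C)(C)C | intermediate
14 | C1 methyl ether of 13 | CO[C@H]1C=C(COC(=O)c3ccccc3)[C@H]2OC(C)(C)O[C@H]2[C@@H]1O[Si](C)(C)C(C)(C)C | intermediate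
15 | [(3S,4S,5R,6R)-4,5,6-trihydroxy-3-methoxycyclohex-1-en-1-yl]methyl benzoate | CO[C@H]1C=C(COC(=O)c2ccccc2)[C@@H](O)[C@@H](O)[C@@H]1O | intermediate
16 | [(3S,4R,5R,6R)-5-(benzoyloxy)-4,6-dihydroxy-3-methoxycyclohex-1-en-1-yl]methyl benzoate, CNP0349013.6 | CO[C@H]1C=C(COC(=O)c2ccccc2)[C@@H](O)[C@@H](OC(=O)c2ccccc2)[C@@H]1O | target

Total step count: 13. Longest linear sequence: 13 steps (1 → 16).

**Steps most likely to fail**

Step 8. Facial selectivity may erode if hydrogen bonding to O5–H is weak. Ene hydroperoxidation at the C7 methylene may compete, or the diene may aromatise during irradiation. The fallback replaces the one-step peroxide bridge by two stereospecific C–O bond formations and sets out from 10.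
- Hydroxyl-directed epoxidation (VO(acac)2 cat., t-BuOOH, toluene, 0 °C) should deliver oxygen to C3=C4 from the face of O5–H and give the upper-face C3,C4-vinyl epoxide F3.
- The zerovalent palladium catalyst Pd(PPh3)4 with acetic acid in THF at 0 °C (Tsuji–Trost type syn-1,4-opening by double inversion) should place acetate on C1 on the same face, giving the C1 acetate diol F4.
- Ketalisation as in step 10 gives the acetonide acetate F5.
- K2CO3/MeOH removes both esters to give the C1,C7-diol F6.
- Selective benzoylation of the primary C7–OH with 9 (pyridine, −40 °C) rejoins the route at 13.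

Step 5. The amidine may be N-alkylated by the allylic bromide. Liberated bromide may epimerise C1, which opens the 1,2-elimination channel, or elimination may run on to the arene. The fallback changes the leaving group from bromide to an oxirane oxygen and sets out from 5.
- K2CO3 in MeOH at 0 °C should close the trans-bromohydrin to the lower-face C1,C6-epoxide F1.
- LiN(SiMe3)2 in THF at −78 °C (base-induced 1,4-eliminative opening of a vinyl oxirane) removes H4 and releases O6 as its alkoxide, which cannot leave again, giving the dienol pivalate F2.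
- TBSOTf/2,6-lutidine then rejoins the route at 7.

Step 13. Acyl transfer may leak to O6 or O4, or the new benzoate may migrate under the amine base. The fallback relies on protecting-group control and sets out from 14.
- Aqueous AcOH (80%) at 40 °C should remove only the ketal and give the O6-silylated C4,C5-diol F7.
- With O6 masked, only the cis pair competes. The same borinate-catalysed benzoylation with 9 at the equatorial O5 gives the O6-silylated dibenzoate F8.
- HF·pyridine in THF at 0 °C, acidic enough to suppress acyl migration, arrives at 16.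

**Further compounds**
F1 | step 5 | methyl 5-(pivaloyloxy)-7-oxabicyclo[4.1.0]hept-2-ene-3-carboxylate, epoxide on the lower face, O5 up | O1[C@@H]2C=C(C(=O)OC)C[C@@H](OC(=O)C(C)(C)C)[C@@H]21
F2 | step 5 | methyl (3R,4R)-4-hydroxy-3-(pivaloyloxy)cyclohexa-1,5-diene-1-carboxylate | C1=CC(C(=O)OC)=C[C@@H](OC(=O)C(C)(C)C)[C@@H]1O
F3 | step 8 | upper-face C3,C4-epoxide of 10 (C1=C2 retained) | C1=C[C@@]2(COC(=O)c3ccccc3)O[C@H]2[C@@H](O)[C@@H]1O[Si](C)(C)C(C)(C)C
F4 | step 8 | C1 acetate of 12 | CC(=O)O[C@H]1C=C(COC(=O)c2ccccc2)[C@@H](O)[C@@H](O)[C@@H]1O[Si](C)(C)C(C)(C)C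
F5 | step 8 | C1 acetate of 13 | CC(=O)O[C@H]1C=C(COC(=O)c3ccccc3)[C@H]2OC(C)(C)O[C@H]2[C@@H]1O[Si](C)(C)C(C)(C)C
F6 | step 8 | C7-debenzoylated 13 (C1–OH and C7–OH free) | O[C@H]1C=C(CO)[C@H]2OC(C)(C)O[C@H]2[C@@H]1O[Si](C)(C)C(C)(C)C
F7 | step 13 | O6-TBS ether of 15 | CO[C@H]1C=C(COC(=O)c2ccccc2)[C@@H](O)[C@@H](O)[C@@H]1O[Si](C)(C)C(C)(C)C
F8 | step 13 | O6-TBS ether of 16 | CO[C@H]1C=C(COC(=O)c2ccccc2)[C@@H](O)[C@@H](OC(=O)c2ccccc2)[C@@H]1O[Si](C)(C)C(C)(C)C
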